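**Plan**

- Retrosynthesis: the pyran ring (ring B) is cut at C2–C3 and then at O1–C2, a five-plus-one disconnection to ortho-vinylphenol 9 and 2-methoxypropene. Compound 9 is cut at the aryl–vinyl bond (Stille), then at C–I, at O–CH3 and at the aryl–acyl bond (Houben–Hoesch), back to phloroglucinol 1 and nitrile 2.
- Forward: ring A comes from 1 and the arylacetyl chain is joined first. The ring-A oxygens are then told apart: MOM on the two unchelated hydroxyls, iodination ortho to the chelated one, and O-methylation of that one. The MOM groups are removed, the vinyl group is put on, and ring B is closed last.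
- Enabling feature (chromene numbering): O1 on C8a can stabilise an oxocarbenium ion at C2. The ring-A oxygens on C8a, C5 and C7 make the vinyl terminus C3 nucleophilic and the C4 benzylic cation stable, so ring B can close at C2–C3 in a Prins-type event that also fixes which oxygen enters the ring.
- Stereochemistry: the target has no stereocentre and its only C=C bond (C3=C4) is endocyclic, so nothing needs to be controlled.

Key step: step 7

**Route**

Step 1
Reactants: 1 phloroglucinol; 2 4-methoxyphenylacetonitrile
Product: 4 2-(4-methoxyphenyl)-1-(2,4,6-trihydroxyphenyl)ethan-1-one, via ketiminium chloride 3 (not isolated)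
Conditions: ZnCl2, HCl (gas), dry Et2O, 0 °C; then H2O, reflux
Reagents that add atoms: water, O
Why: Houben–Hoesch acylation of the symmetric triol by the nitrile should give the ketiminium salt, which water hydrolyses to the ketone; all three ring carbons are equivalent and the acylated ring is deactivated toward a second acylation.

Step 2
Reactants: 4 2-(4-methoxyphenyl)-1-(2,4,6-trihydroxyphenyl)ethan-1-one
Product: 5 1-[2-hydroxy-4,6-bis(methoxymethoxy)phenyl]-2-(4-methoxyphenyl)ethan-1-one
Conditions: MOMCl (2.2 equiv), i-Pr2NEt (3 equiv), CH2Cl2, 0 °C to rt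
Reagents that add atoms: chloromethyl methyl ether, COCCl
Why: Selective Williamson-type O-alkylation should take the para hydroxyl and one of the two equivalent ortho hydroxyls, while the last ortho hydroxyl is held in a hydrogen bond to the ketone and stays free, as is usual for 2,4,6-trihydroxyaryl ketones.

Step 3
Reactants: 5 1-[2-hydroxy-4,6-bis(methoxymethoxy)phenyl]-2-(4-methoxyphenyl)ethan-1-one
Product: 6 1-[2-hydroxy-3-iodo-4,6-bis(methoxymethoxy)phenyl]-2-(4-methoxyphenyl)ethan-1-one
Conditions: NIS (1.05 equiv), DMF, 0 °C to rt, dark
Reagents that add atoms: N-iodosuccinimide, O=C1CCC(=O)N1I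
Why: Electrophilic aromatic iodination should be directed by the single free, chelated hydroxyl to its ortho carbon, the other free ring carbon lying between two MOM ethers; this places the future vinyl carbon next to the hydroxyl that becomes the methoxy group.

Step 4
Reactants: 6 1-[2-hydroxy-3-iodo-4,6-bis(methoxymethoxy)phenyl]-2-(4-methoxyphenyl)ethan-1-one
Product: 7 1-[3-iodo-2-methoxy-4,6-bis(methoxymethoxy)phenyl]-2-(4-methoxyphenyl)ethan-1-one
Conditions: MeI (1.5 equiv), K2CO3, DMF, rt
Reagents that add atoms: iodomethane, CI
Why: Williamson O-methylation of the only free phenol; under K2CO3 the phenoxide forms far more readily than the ketone enolate, so C-methylation of the benzylic methylene should not compete.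

Step 5
Reactants: 7 1-[3-iodo-2-methoxy-4,6-bis(methoxymethoxy)phenyl]-2-(4-methoxyphenyl)ethan-1-one
Product: 8 1-(4,6-dihydroxy-3-iodo-2-methoxyphenyl)-2-(4-methoxyphenyl)ethan-1-one
Conditions: 3 M HCl (aq), MeOH, 50 °C
Reagents that add atoms: none
Why: Acid-catalysed acetal exchange with methanol should remove both MOM ethers; it is placed before the vinylation because a MOM acetal next to a vinyl group would itself ionise and cyclise under acid.

Step 6
Reactants: 8 1-(4,6-dihydroxy-3-iodo-2-methoxyphenyl)-2-(4-methoxyphenyl)ethan-1-one
Product: 9 1-(3-ethenyl-4,6-dihydroxy-2-methoxyphenyl)-2-(4-methoxyphenyl)ethan-1-one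
Conditions: Bu3SnCH=CH2 (1.5 equiv), Pd(PPh3)4 (5 mol %), BHT (trace), degassed toluene, 90 °C
Reagents that add atoms: tributyl(vinyl)stannane, C=C[Sn](CCCC)(CCCC)CCCC
Why: Stille cross-coupling at the aryl iodide runs under neutral conditions that tolerate free phenols and the enolisable ketone, and it leaves only the 4-hydroxyl ortho to the new vinyl group.

Step 7
Reactants: 9 1-(3-ethenyl-4,6-dihydroxy-2-methoxyphenyl)-2-(4-methoxyphenyl)ethan-1-one
Product: 11 1-(7-hydroxy-5-methoxy-2,2-dimethyl-2H-chromen-6-yl)-2-(4-methoxyphenyl)ethan-1-one, via mixed ketal 10 (not isolated)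
Conditions: 2-methoxypropene (1.5 equiv, in two portions), (±)-camphor-10-sulfonic acid (10 mol %), 4 Å MS, CH2Cl2, −20 °C to rt; Et3N quench
Reagents that add atoms: 2-methoxypropene, C=C(C)OC
Why: Proposed new method: Acid-catalysed addition of the 4-hydroxyl of 9 to 2-methoxypropene should give mixed ketal 10, whose loss of methanol forms an aryloxy oxocarbenium ion at the future C2; the terminal carbon of the ortho vinyl group (future C3) attacks it to make the C2–C3 bond, and the C4 benzylic cation so formed loses a C3 proton to give the C3=C4 bond of ring B. The closest known reaction type is the alkene-terminated Prins (oxocarbenium–olefin) cyclisation of mixed acetals of homoallylic alcohols to dihydropyrans, here extended to a phenol-derived ketone ketal in which the ortho-vinylphenol plays the part of the homoallylic alcohol. The pyran ring closes in a 6-endo-trig mode at the alkene. No stereocentre is formed. The step needs Markovnikov regioselectivity and closure on the correct oxygen: attack through C3 is secured because the C4 cation is stabilised by O1 on C8a, the C5 methoxy group and the C7 hydroxyl, and only the 4-hydroxyl of 9 is ortho to the vinyl group, the other hydroxyl being para to it and hydrogen-bonded to the ketone. Ionisation of 10 back to 9 is reversible and unproductive, whereas C–C bond formation and proton loss are irreversible, which should funnel the material to 11.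

**Compound list**

1 | phloroglucinol (benzene-1,3,5-triol) | Oc1cc(O)cc(O)c1 | starting material
2 | 4-methoxyphenylacetonitrile | COc1ccc(CC#N)cc1 | starting material
3 | 2-(4-methoxyphenyl)-1-(2,4,6-trihydroxyphenyl)ethan-1-iminium chloride | COc1ccc(CC(=[NH2+])c2c(O)cc(O)cc2O)cc1.[Cl-] | intermediate (not isolated)
4 | 2-(4-methoxyphenyl)-1-(2,4,6-trihydroxyphenyl)ethan-1-one | COc1ccc(CC(=O)c2c(O)cc(O)cc2O)cc1 | intermediate
5 | 1-[2-hydroxy-4,6-bis(methoxymethoxy)phenyl]-2-(4-methoxyphenyl)ethan-1-one | COCOc1cc(O)c(C(=O)Cc2ccc(OC)cc2)c(OCOC)c1 | intermediate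
6 | 1-[2-hydroxy-3-iodo-4,6-bis(methoxymethoxy)phenyl]-2-(4-methoxyphenyl)ethan-1-one | COCOc1cc(OCOC)c(C(=O)Cc2ccc(OC)cc2)c(O)c1I | intermediate
7 | 1-[3-iodo-2-methoxy-4,6-bis(methoxymethoxy)phenyl]-2-(4-methoxyphenyl)ethan-1-one | COCOc1cc(OCOC)c(C(=O)Cc2ccc(OC)cc2)c(OC)c1I | intermediate
8 | 1-(4,6-dihydroxy-3-iodo-2-methoxyphenyl)-2-(4-methoxyphenyl)ethan-1-one | COc1ccc(CC(=O)c2c(O)cc(O)c(I)c2OC)cc1 | intermediate
9 | 1-(3-ethenyl-4,6-dihydroxy-2-methoxyphenyl)-2-(4-methoxyphenyl)ethan-1-one | COc1ccc(CC(=O)c2c(O)cc(O)c(C=C)c2OC)cc1 | intermediate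
10 | 1-[3-ethenyl-6-hydroxy-2-methoxy-4-(2-methoxypropan-2-yloxy)phenyl]-2-(4-methoxyphenyl)ethan-1-one | COc1ccc(CC(=O)c2c(O)cc(OC(C)(C)OC)c(C=C)c2OC)cc1 | intermediate (not isolated)
11 | 1-(7-hydroxy-5-methoxy-2,2-dimethyl-2H-chromen-6-yl)-2-(4-methoxyphenyl)ethan-1-one | COc1ccc(CC(=O)c2c(O)cc3c(c2OC)C=CC(C)(C)O3)cc1 | target

**Summary**

Total step count: 7. Longest linear sequence: 7 steps (from 1 or 2 to 11).

Steps most likely to fail:

1. Step 7 (Proposed new method). The mixed ketal may ionise mainly by loss of the phenol instead of methanol, and the electron-rich styrene may be protonated and oligomerise before the C–C bond forms. Fallback with known chemistry, setting out from 9: olefin cross-metathesis with 2-methylbut-3-en-2-ol (second-generation Grubbs catalyst, RuCl2(=CHPh)(H2IMes)(PCy3), CH2Cl2, 40 °C) should give (E)-1-[4,6-dihydroxy-3-(3-hydroxy-3-methylbut-1-en-1-yl)-2-methoxyphenyl]-2-(4-methoxyphenyl)ethan-1-one F1. Warming F1 with catalytic pyridinium p-toluenesulfonate in toluene should ionise the tertiary allylic alcohol and close the pyran ring through the neighbouring 4-hydroxyl (ortho-quinone methide, oxa-6π closure), with loss of water, which comes back to the route at 11.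

2. Step 3. Regiocontrol may be lost by attack of the iodinating agent at the ring carbon between the two MOM ethers, or by over-iodination. Fallback, setting out from 4: mono-iodination of the symmetric triol (I2, NaHCO3, THF–H2O, 0 °C), in which both free ring carbons are equivalent, should give 2-(4-methoxyphenyl)-1-(2,4,6-trihydroxy-3-iodophenyl)ethan-1-one F2. Bis-MOM protection of F2 under the conditions of step 2 should then take the para hydroxyl and the ortho hydroxyl remote from iodine, leaving free the hydroxyl flanked by iodine and the acyl group (the most hindered and the chelated one), which comes back to the route at 6.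

3. Step 6. Oxidative addition and transmetalation may be slow at the iodide flanked by a methoxy group and a free hydroxyl, and the vinylphenol product may undergo Heck-type oligomerisation or polymerise on heating. Fallback, setting out from 7 (the MOM-protected iodide): Heck reaction with 2-methylbut-3-en-2-ol (Pd(OAc)2, P(o-tol)3, Et3N, DMF, 100 °C) should give (E)-1-[3-(3-hydroxy-3-methylbut-1-en-1-yl)-2-methoxy-4,6-bis(methoxymethoxy)phenyl]-2-(4-methoxyphenyl)ethan-1-one F3. Treatment of F3 with 3 M HCl in MeOH–THF at 40 °C should remove both MOM groups and cyclodehydrate the liberated allylic alcohol in the same flask, which bypasses 8 and 9 and comes back to the route at 11.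

**Further compounds**

F1 | step 7 | (E)-1-[4,6-dihydroxy-3-(3-hydroxy-3-methylbut-1-en-1-yl)-2-methoxyphenyl]-2-(4-methoxyphenyl)ethan-1-one | COc1ccc(CC(=O)c2c(O)cc(O)c(/C=C/C(C)(C)O)c2OC)cc1
F2 | step 3 | 2-(4-methoxyphenyl)-1-(2,4,6-trihydroxy-3-iodophenyl)ethan-1-one | COc1ccc(CC(=O)c2c(O)cc(O)c(I)c2O)cc1
F3 | step 6 | (E)-1-[3-(3-hydroxy-3-methylbut-1-en-1-yl)-2-methoxy-4,6-bis(methoxymethoxy)phenyl]-2-(4-methoxyphenyl)ethan-1-one | COCOc1cc(OCOC)c(C(=O)Cc2ccc(OC)cc2)c(OC)c1/C=C/C(C)(C)O
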